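The readings come from a simulation for an exercise; scatter was added.

The substrate left over at the end tells me how far along a flask is, so I reckon that first.

| flask | substrate | partner | scavenger | remark | time |
|---|---|---|---|---|---|
| noon | 0.30 M | 0.30 M | 0.090 M | run made earlier |  |
| spring | 0.30 M | 0.86 M | 0.090 M | run made earlier |  |
| Thursday's | 0.30 M | 0.450 M | 0.0900 M |  | 30 min |
| Sunday's | 0.30 M | 1.20 M | 0.0900 M |  | 30 min |
| Saturday's | 0.30 M | 0.750 M | 0.0900 M |  | 30 min |

| noon: time / min | noon: mono adduct / % | spring: time / min | spring: mono adduct / % |
|---|---|---|---|
| 5.00 | 8.8 | 2.00 | 9.8 |
| 10.0 | 12.2 | 6.00 | 19.3 |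
| 15.0 | 14.7 | 10.0 | 26.0 |
| 20.0 | 22.7 | 15.0 | 31.5 |
| 25.0 | 24.4 | 25.0 | 38.6 |
| 30.0 | 25.2 | 30.0 | 39.7 |

(readings scatter by 1 percentage point)

- which of these holds the largest part of the substrate at the end of Thursday's (double product / substrate / mono adduct)
- which of these holds the largest part of the substrate at the end of Sunday's (double product / substrate / mono adduct)
- which of these holds the largest part of the substrate at the end of Saturday's (double product / substrate / mono adduct)
- how much mono adduct is there at the end of Sunday's, in percent of the substrate charged

- amounts and yields of mono adduct count crystals too
- amounts and yields of released group count idle adduct too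
- given per volume of solution although it is solid: crystals
- the analysis behind the earlier runs scatters by 1 percentage point, standard deviation
- steps under discussion: substrate + partner -> mono adduct + released group; partner + mono adduct -> double product + released group; partner -> decomposed reagent; substrate + released group <-> idle adduct; scavenger + released group -> scavenged by-product; crystals <-> mono adduct

I follow one substrate molecule through the flask. The first spring reading, with partner taken as steady (pseudo-first-order), gives its life on Sunday's:

life = 2.00 min × 0.86 M / (9.8% × 1.20 M) = 14.6 min

lives = 30 min / life = 2.05

I call this count the run length in lives; with partner steady, a molecule's chance of staying free is one over e to that power.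

On Sunday's, my ladder has three rungs before the end. At the starting rate, release matches the scavenger's charge by 4.39 min, sooner than the life. Next comes the life itself. Then, at 17.9 min, well before the end, Sunday's reaches the lives at which the spring run read 38.6%.

With substrate and scavenger charges held, I read mono adduct from the spring run at equal lives. By this reckoning free substrate comes to 46.3% on Thursday's, 27.7% on Saturday's and 12.9% on Sunday's. Mono adduct reads about 31.5% for Thursday's and 38.6% for Saturday's. For Sunday's the spring run stops short, at 1.47 lives against 2.05, so I take its last reading, 39.7%, as my figure. On Sunday's, 47.4% remains for double product and idle adduct, so double product is my danger there.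

The forecast says substrate, mono adduct and mono adduct for Thursday's, Sunday's and Saturday's, with 43% (36% to 50%) of mono adduct on Sunday's, above my figure. It adds: “Crystals may protect it from over-reaction”.

The flasks give substrate, mono adduct and mono adduct, and 40.7% of mono adduct on Sunday's.

    substrate + partner → mono adduct + released group (k = 0.00117 L mol⁻¹ s⁻¹)
    partner + mono adduct → double product + released group (k = 0.00348 L mol⁻¹ s⁻¹)
    partner → decomposed reagent (k = 1.89 × 10⁻⁴ s⁻¹)
    substrate + released group ⇌ idle adduct, settled at all times (K = 3.70 L mol⁻¹)
    scavenger + released group → scavenged by-product (k = 0.0253 L mol⁻¹ s⁻¹)
    crystals ⇌ mono adduct, rate k6*(cs6 - [mono adduct]) while solid is left; crystals form when [mono adduct] > cs6 (solubility = 10.0 mM, k = 0.00815 s⁻¹)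

On Sunday's, free substrate is 16% against my 12.9%, with 11.3% more held as idle adduct. On Sunday's, partner's half-life by decomposition alone, 61 min, is longer than the run's 30 min, and 50% of the partner is left at 30.0 min.

The neighbour charged with 0.18 M of substrate keeps Sunday's partner and time, so it has the same 2.05 lives and I expect about 12.9% free substrate again. It gives 15.4%, but with 34.9% of mono adduct and 42.9% of double product, so double product holds the most.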